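**Retrosynthetic overview**

- Last C=C bond: Horner–Wadsworth–Emmons disconnection at C2=C3 of the dienoate, between the phosphonoacetate of the cis-5-hydroxy-δ-lactone and an (E)-2-methyl enal that carries the 1,4-diol as a seven-membered acetonide; acetonide hydrolysis ends the synthesis.
- Lactone (the only ring built): furan ring expansion of a furfuryl alcohol to a pyranone, internal redox isomerisation to the keto-lactone, then cis-selective ketone reduction.
- Furfuryl alcohol: Felkin–Anh addition of 2-furyllithium to (2S,4R,6E)-2,4,6-trimethyloct-6-enal, which comes from decarboxylative alkenylation of an aldehyde-acid with (E)-2-bromobut-2-ene.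
- Key step: the aldehyde-acid comes from 3,5-dimethylphenol by arene hydrogenation to the meso cis-ketone, enantioselective desymmetrising enolisation with a chiral lithium amide, and ozonolysis; the former phenol carbon later leaves as CO2.
- Enal: desymmetrising asymmetric hydroformylation of 2,2-dimethyl-4,7-dihydro-1,3-dioxepine, then Wittig olefination; the dioxepane ring is carried from the starting material.

Assumption: the (S,S)-amide in step 2 and the (S,S)-Ph-BPE ligand in step 9 are taken to give the enantiomers drawn; if either sense proves opposite, the mirror-image amide or ligand is used.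

**Route**

Step 1
Reactants: 1 3,5-dimethylphenol
Product: 2 cis-3,5-dimethylcyclohexan-1-one (meso)
Conditions: H2 (10 bar), Pd/C (5 wt %), AlCl3 (10 mol %), CH2Cl2, 50 °C; fractional distillation
Reagents that add atoms: none
Why: Partial heterogeneous hydrogenation of a phenol to the cyclohexanone: the flat arene takes up hydrogen from one catalyst face, so the two methyl-bearing carbons are set cis (meso, about 9:1 expected, trans isomer distilled off), and the enol tautomerises to the ketone, which palladium reduces only slowly.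

Step 2
Reactants: 2 cis-3,5-dimethylcyclohexan-1-one
Product: 4 trimethyl{[(3S,5R)-3,5-dimethylcyclohex-1-en-1-yl]oxy}silane, via lithium enolate 3 (not isolated)
Conditions: LiN[(S)-CH(CH3)Ph]2 (from the amine and n-BuLi), LiCl, Me3SiCl (internal quench), THF, −100 to −78 °C
Reagents that add atoms: chlorotrimethylsilane, C[Si](C)(C)Cl
Why: Enantioselective deprotonation of a meso ketone with a chiral lithium amide (desymmetrisation): the base removes one of the two enantiotopic axial α-protons, which fixes C3 as S and C5 as R and so sets the absolute configuration of both methyl centres of the side chain (about 90 % ee expected; the minor enantiomer is purged as a diastereomer after step 12).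

Step 3
Reactants: 4 trimethyl{[(3S,5R)-3,5-dimethylcyclohex-1-en-1-yl]oxy}silane
Product: 5 (3R,5S)-3,5-dimethyl-6-oxohexanoic acid
Conditions: O3, CH2Cl2/MeOH (9:1), −78 °C; then Me2S, −78 °C to rt; aqueous work-up
Reagents that add atoms: ozone, [O-][O+]=O
Why: Ozonolysis of a silyl enol ether with reductive work-up cuts the C1=C2 bond, so the enol carbon becomes the carboxylic acid and the former α-CH becomes the aldehyde, with neither methyl stereocentre touched.

Step 4
Reactants: 5 (3R,5S)-3,5-dimethyl-6-oxohexanoic acid; 6 (E)-2-bromobut-2-ene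
Product: 8 (2S,4R,6E)-2,4,6-trimethyloct-6-enal, via N-acyloxyphthalimide ester 7 (not isolated)
Conditions: N-hydroxyphthalimide, DIC, CH2Cl2, rt; solvent switch; then 6 (2 equiv), NiBr2(dme) (10 mol %), 4,4′-di-tert-butyl-2,2′-bipyridine (10 mol %), Zn dust (2 equiv), DMA, rt
Reagents that add atoms: none
Why: Nickel-catalysed decarboxylative cross-electrophile coupling of a redox-active ester with an alkenyl bromide: the primary radical left after loss of CO2 is not a stereocentre, it is captured at nickel and joined to the butenyl group with retention of the E geometry, and no basic organometallic is present to attack the aldehyde.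

Step 5
Reactants: 8 (2S,4R,6E)-2,4,6-trimethyloct-6-enal; 9 furan
Product: 11 (1R,2S,4R,6E)-1-(furan-2-yl)-2,4,6-trimethyloct-6-en-1-ol, via 2-furyllithium 10 (not isolated)
Conditions: 9, n-BuLi, THF, 0 °C; then 8, −78 °C; aq. NH4Cl; chromatography
Reagents that add atoms: none
Why: 1,2-Addition of an aryllithium to an α-methyl aldehyde under Felkin–Anh control gives the 1,2-syn carbinol (new centre R) as the major diastereomer (about 4:1 expected, minor epimer removed by chromatography).

Step 6
Reactants: 11 (1R,2S,4R,6E)-1-(furan-2-yl)-2,4,6-trimethyloct-6-en-1-ol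
Product: 12 (2R)-2-[(2S,4R,6E)-4,6-dimethyloct-6-en-2-yl]-6-hydroxy-2H-pyran-3(6H)-one (anomer mixture)
Conditions: VO(acac)2 (5 mol %), t-BuOOH (1.5 equiv), CH2Cl2, 0 °C to rt
Reagents that add atoms: tert-butyl hydroperoxide, CC(C)(C)OO
Why: Achmatowicz rearrangement (hydroxyl-directed, vanadium-catalysed oxidative ring expansion): the furan is dearomatised to the pyranone with the carbinol centre retained as C2, and the isolated trisubstituted alkene is not epoxidised because it lacks a directing hydroxyl.

Step 7
Reactants: 12 (2R)-2-[(2S,4R,6E)-4,6-dimethyloct-6-en-2-yl]-6-hydroxy-2H-pyran-3(6H)-one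
Product: 13 (6R)-6-[(2S,4R,6E)-4,6-dimethyloct-6-en-2-yl]dihydro-2H-pyran-2,5(6H)-dione
Conditions: [Ir(cod)Cl]2 (2.5 mol %), 2,6-Cl2C6H3CO2H (10 mol %), CHCl3, rt
Reagents that add atoms: none
Why: Iridium-catalysed internal redox isomerisation of an allylic lactol (allylic alcohol to carbonyl isomerisation: β-hydride elimination from the iridium lactolate, then conjugate return of the hydride to the enone) gives the saturated keto-δ-lactone without external oxidant or reductant and without touching C6.

Step 8
Reactants: 13 (6R)-6-[(2S,4R,6E)-4,6-dimethyloct-6-en-2-yl]dihydro-2H-pyran-2,5(6H)-dione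
Product: 14 (5R,6R)-6-[(2S,4R,6E)-4,6-dimethyloct-6-en-2-yl]-5-hydroxytetrahydro-2H-pyran-2-one
Conditions: LiBH(s-Bu)3 (1.1 equiv), THF, −78 °C; AcOH quench at −78 °C
Reagents that add atoms: none
Why: Diastereoselective ketone reduction with a bulky hydride: attack on the C5 carbonyl from the face opposite the C6 side chain gives the cis (5R,6R) alcohol, the lactone carbonyl is not reduced at −78 °C, and the cold acidic quench prevents translactonisation to the γ-lactone.

Step 9
Reactants: 15 2,2-dimethyl-4,7-dihydro-1,3-dioxepine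
Product: 16 (5S)-2,2-dimethyl-1,3-dioxepane-5-carbaldehyde
Conditions: Rh(acac)(CO)2 (0.5 mol %), (S,S)-Ph-BPE (0.6 mol %), CO/H2 (1:1, 10 bar), toluene, 60 °C
Reagents that add atoms: carbon monoxide, [C-]#[O+]
Why: Rhodium-catalysed asymmetric hydroformylation as an enantioselective desymmetrisation: the two faces of each olefinic carbon of the mirror-symmetric cis-alkene are enantiotopic and the chiral bisphospholane rhodium hydride selects one, setting the formyl-bearing centre that becomes C6 of the acyl chain.

Step 10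
Reactants: 16 (5S)-2,2-dimethyl-1,3-dioxepane-5-carbaldehyde; 17 2-(triphenyl-λ5-phosphanylidene)propanal
Product: 18 (2E)-3-[(5R)-2,2-dimethyl-1,3-dioxepan-5-yl]-2-methylprop-2-enal
Conditions: 17 (1.2 equiv), toluene, 80 °C
Reagents that add atoms: none
Why: Wittig olefination with a stabilised ylide gives the (E)-2-methyl enal with high E selectivity under neutral conditions that leave the α-stereocentre intact (its descriptor changes from S to R only because of the priority rules).

Step 11
Reactants: 14 (5R,6R)-6-[(2S,4R,6E)-4,6-dimethyloct-6-en-2-yl]-5-hydroxytetrahydro-2H-pyran-2-one; 19 (diethoxyphosphoryl)acetic acid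
Product: 20 (2R,3R)-2-[(2S,4R,6E)-4,6-dimethyloct-6-en-2-yl]-6-oxotetrahydro-2H-pyran-3-yl 2-(diethoxyphosphoryl)acetate
Conditions: 19, DCC, DMAP (10 mol %), CH2Cl2, 0 °C
Reagents that add atoms: none
Why: Steglich esterification of the secondary alcohol with a small unhindered acid proceeds with retention at C5 and is fast enough to outrun lactone migration.

Step 12
Reactants: 20 (2R,3R)-2-[(2S,4R,6E)-4,6-dimethyloct-6-en-2-yl]-6-oxotetrahydro-2H-pyran-3-yl 2-(diethoxyphosphoryl)acetate; 18 (2E)-3-[(5R)-2,2-dimethyl-1,3-dioxepan-5-yl]-2-methylprop-2-enal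
Product: 21 (2R,3R)-2-[(2S,4R,6E)-4,6-dimethyloct-6-en-2-yl]-6-oxotetrahydro-2H-pyran-3-yl (2E,4E)-5-[(5R)-2,2-dimethyl-1,3-dioxepan-5-yl]-4-methylpenta-2,4-dienoate
Conditions: LiCl, i-Pr2NEt, MeCN, rt
Reagents that add atoms: none
Why: Horner–Wadsworth–Emmons olefination under Masamune–Roush conditions forms the (2E) double bond, and the mild amine/LiCl base leaves the lactone, the ester and the allylic stereocentre untouched.

Step 13
Reactants: 21 the acetonide-protected dienoate from step 12
Product: 22 (2R,3R)-2-[(2S,4R,6E)-4,6-dimethyloct-6-en-2-yl]-6-oxotetrahydro-2H-pyran-3-yl (2E,4E,6R)-8-hydroxy-6-(hydroxymethyl)-4-methylocta-2,4-dienoate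
Conditions: AcOH/THF/H2O (3:1:1), rt
Reagents that add atoms: none
Why: Acid-catalysed acetal hydrolysis of the strained seven-membered acetonide frees the 1,4-diol under conditions that leave the δ-lactone, the dienoate and the trisubstituted alkene intact.

**Compound list**

1 | 3,5-dimethylphenol | Cc1cc(C)cc(O)c1 | starting material
2 | cis-3,5-dimethylcyclohexan-1-one (meso) | C[C@@H]1CC(=O)C[C@H](C)C1 | intermediate
3 | lithium (3S,5R)-3,5-dimethylcyclohex-1-en-1-olate (not isolated) | C[C@@H]1C=C([O-])C[C@H](C)C1.[Li+] | intermediate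
4 | trimethyl{[(3S,5R)-3,5-dimethylcyclohex-1-en-1-yl]oxy}silane | C[C@@H]1C=C(O[Si](C)(C)C)C[C@H](C)C1 | intermediate
5 | (3R,5S)-3,5-dimethyl-6-oxohexanoic acid | OC(=O)C[C@H](C)C[C@H](C)C=O | intermediate
6 | (E)-2-bromobut-2-ene | C/C=C(\C)Br | starting material
7 | 1,3-dioxoisoindolin-2-yl (3R,5S)-3,5-dimethyl-6-oxohexanoate (not isolated) | O=C(C[C@H](C)C[C@H](C)C=O)ON1C(=O)c2ccccc2C1=O | intermediate
8 | (2S,4R,6E)-2,4,6-trimethyloct-6-enal | C/C=C(\C)C[C@H](C)C[C@H](C)C=O | intermediate
9 | furan | c1ccoc1 | starting material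
10 | 2-furyllithium (not isolated) | [Li]c1ccco1 | intermediate
11 | (1R,2S,4R,6E)-1-(furan-2-yl)-2,4,6-trimethyloct-6-en-1-ol | C/C=C(\C)C[C@H](C)C[C@H](C)[C@@H](O)c1ccco1 | intermediate
12 | (2R)-2-[(2S,4R,6E)-4,6-dimethyloct-6-en-2-yl]-6-hydroxy-2H-pyran-3(6H)-one, anomer mixture | C/C=C(\C)C[C@H](C)C[C@H](C)[C@H]1OC(O)C=CC1=O | intermediate
13 | (6R)-6-[(2S,4R,6E)-4,6-dimethyloct-6-en-2-yl]dihydro-2H-pyran-2,5(6H)-dione | C/C=C(\C)C[C@H](C)C[C@H](C)[C@H]1OC(=O)CCC1=O | intermediate
14 | (5R,6R)-6-[(2S,4R,6E)-4,6-dimethyloct-6-en-2-yl]-5-hydroxytetrahydro-2H-pyran-2-one | C/C=C(\C)C[C@H](C)C[C@H](C)[C@H]1OC(=O)CC[C@H]1O | intermediate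
15 | 2,2-dimethyl-4,7-dihydro-1,3-dioxepine | CC1(C)OCC=CCO1 | starting material
16 | (5S)-2,2-dimethyl-1,3-dioxepane-5-carbaldehyde | O=C[C@H](COC1(C)C)CCO1 | intermediate
17 | 2-(triphenyl-λ5-phosphanylidene)propanal | CC(C=O)=P(c1ccccc1)(c1ccccc1)c1ccccc1 | starting material
18 | (2E)-3-[(5R)-2,2-dimethyl-1,3-dioxepan-5-yl]-2-methylprop-2-enal | O=C/C(C)=C/[C@H](COC1(C)C)CCO1 | intermediate
19 | (diethoxyphosphoryl)acetic acid | OC(=O)CP(=O)(OCC)OCC | starting material
20 | (2R,3R)-2-[(2S,4R,6E)-4,6-dimethyloct-6-en-2-yl]-6-oxotetrahydro-2H-pyran-3-yl 2-(diethoxyphosphoryl)acetate | C/C=C(\C)C[C@H](C)C[C@H](C)[C@H]1OC(=O)CC[C@H]1OC(=O)CP(=O)(OCC)OCC | intermediate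
21 | (2R,3R)-2-[(2S,4R,6E)-4,6-dimethyloct-6-en-2-yl]-6-oxotetrahydro-2H-pyran-3-yl (2E,4E)-5-[(5R)-2,2-dimethyl-1,3-dioxepan-5-yl]-4-methylpenta-2,4-dienoate | C/C=C(\C)C[C@H](C)C[C@H](C)[C@H]1OC(=O)CC[C@H]1OC(=O)/C=C/C(C)=C/[C@H](COC2(C)C)CCO2 | intermediate
22 | (2R,3R)-2-[(2S,4R,6E)-4,6-dimethyloct-6-en-2-yl]-6-oxotetrahydro-2H-pyran-3-yl (2E,4E,6R)-8-hydroxy-6-(hydroxymethyl)-4-methylocta-2,4-dienoate | C/C=C(\C)C[C@H](C)C[C@H](C)[C@H]1OC(=O)CC[C@H]1OC(=O)/C=C/C(C)=C/[C@H](CO)CCO | target

**Step count**

Total: 13 steps. Longest linear sequence: 11 steps (steps 1 to 8, then 11 to 13); steps 9 and 10 form the side branch.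

**Three steps most likely to fail**

Step 4, the decarboxylative alkenylation next to a free, epimerisable aldehyde: zinc and nickel may attack or epimerise the formyl group, and the primary radical may abstract the formyl hydrogen. The fallback sets out from 5 and comes back at 8. NaBH4 reduces the aldehyde of 5 to give (3R,5S)-6-hydroxy-3,5-dimethylhexanoic acid F1. N-hydroxyphthalimide and DIC convert it into 1,3-dioxoisoindolin-2-yl (3R,5S)-6-hydroxy-3,5-dimethylhexanoate F2, which is coupled with 6 under NiBr2(dme)/Zn to give (2S,4R,6E)-2,4,6-trimethyloct-6-en-1-ol F3. Dess–Martin oxidation of F3 gives 8, so the aldehyde is only revealed after the radical step.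

Step 7, the iridium redox isomerisation: the catalyst may stall on this hindered lactol or migrate the side-chain alkene. The fallback sets out from 12 and comes back at 13 by an oxidation and reduction pair in place of the isomerisation. CrO3/H2SO4 in acetone at 0 °C oxidises the lactol to (6R)-6-[(2S,4R,6E)-4,6-dimethyloct-6-en-2-yl]-2H-pyran-2,5(6H)-dione F4, and Zn in AcOH then reduces the ene-dione C=C to give 13.

Step 8, the cis-selective reduction: facial selectivity may be poor, or the lithium alkoxide may translactonise to the γ-lactone.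

**Further compounds**

F1 | step 4 | (3R,5S)-6-hydroxy-3,5-dimethylhexanoic acid | OC(=O)C[C@H](C)C[C@H](C)CO
F2 | step 4 | 1,3-dioxoisoindolin-2-yl (3R,5S)-6-hydroxy-3,5-dimethylhexanoate | O=C(C[C@H](C)C[C@H](C)CO)ON1C(=O)c2ccccc2C1=O
F3 | step 4 | (2S,4R,6E)-2,4,6-trimethyloct-6-en-1-ol | C/C=C(\C)C[C@H](C)C[C@H](C)CO
F4 | step 7 | (6R)-6-[(2S,4R,6E)-4,6-dimethyloct-6-en-2-yl]-2H-pyran-2,5(6H)-dione | C/C=C(\C)C[C@H](C)C[C@H](C)[C@H]1OC(=O)C=CC1=O
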